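The data come from a simulation for substances that don't exist.

- Time is my axis: two earlier runs were followed to 80.0 min, and two new flasks are to be read at 80 min.

| flask | starting material | reagent | remark | time |
|---|---|---|---|---|
| Wednesday's | 1 M | 1.1 M | run made earlier |  |
| Saturday's | 1 M | 1.4 M | run made earlier |  |
| north-west | 1.0 M | 0.900 M |  | 80 min |
| south-west | 1.0 M | 1.20 M |  | 80 min |

| run | time / min | starting material / % | product / % |
|---|---|---|---|
| Wednesday's | 12.0 | 96.0 | 3.7 |
| Wednesday's | 25.0 | 94.2 | 6.7 |
| Wednesday's | 40.0 | 93.0 | 7.0 |
| Wednesday's | 50.0 | 91.8 | 8.0 |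
| Wednesday's | 60.0 | 90.5 | 8.6 |
| Wednesday's | 80.0 | 89.1 | 10.9 |
| Saturday's | 6.00 | 97.1 | 1.7 |
| Saturday's | 10.0 | 95.5 | 3.4 |
| Saturday's | 20.0 | 94.3 | 5.0 |
| Saturday's | 30.0 | 93.0 | 6.9 |
| Saturday's | 50.0 | 90.8 | 9.0 |
| Saturday's | 80.0 | 88.0 | 11.3 |

(readings scatter by 0.5 percentage points)



* part of the starting material that has reacted at the end, north-west
* part of the starting material that has reacted at the end, south-west
* what raising the concentration of reagent from its lowest to its highest value here does to the part of the starting material that has reacted (changes below 5 percentage points count as none) (no change / it rises / it falls)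

- On the first rung, Saturday's first reading of 1.7% product after 6.00 min gives an opening pace of 0.00283 min⁻¹, a reading that, held constant, corresponds to an emptying time of 353 min for the starting material.
- On the next rung I reckon round one: that straight line gives 22.6% at 80.0 min, but Saturday's reading is 11.3%, about half of it. The pace in Saturday's flask has therefore sunk within a span shorter than the emptying time.
- On the last rung stand the charges: Saturday's flask still shows 88.0% starting material, and at one reagent per product its product has taken 0.113 M of 1.4 M reagent.
- In round two I put the first answer back and assume that the pace falls in inverse proportion to what has formed, so the squared fraction reacted grows in step with time. Saturday's readings give 1.59 × 10⁻⁴ min⁻¹ at 30.0 min and 1.60 × 10⁻⁴ min⁻¹ at 80.0 min.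
- I also assume proportionality to reagent. The final product readings, taken as the fraction reacted, then give 1.35 × 10⁻⁴ M⁻¹ min⁻¹ on Wednesday and 1.14 × 10⁻⁴ M⁻¹ min⁻¹ on Saturday, with mean 1.25 × 10⁻⁴ M⁻¹ min⁻¹: my root constant, the squared fraction reacted divided by time and by reagent concentration.
- One square root per flask gives me 9.47% north-west and 10.9% south-west. Their gap of 1.4 percentage points is below the margin, so I expect no change.
- The forecast says 10.3% north-west, 11.2% south-west and no change, having seen that each curve “slows, roughly as the square root of time”. Its north-west figure stands above mine.

- The flask gives 9.26% reacted north-west and 11.1% south-west; the trend is no change, with a change of 1.9 points.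

    starting material ⇌ intermediate + leaving ligand (K = 2.30 × 10⁻⁴ M, k = 0.00900 min⁻¹)
    reagent + intermediate → product (k = 0.240 M⁻¹ min⁻¹)
    reagent + leaving ligand ⇌ idle adduct, settled at all times (K = 0.690 M⁻¹)

- In north-west at 80.0 min, the intermediate is made at 0.964 of the rate at which it is used up, each step taken net, close to a steady state. The north-west result, squared and divided by time and reagent, is 1.19 × 10⁻⁴ M⁻¹ min⁻¹, against my root constant of 1.25 × 10⁻⁴ M⁻¹ min⁻¹. For north-west read at 3.0 h, the root constant gives 14.2%, and that flask stands at 13.7% reacted.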